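No rate constants are given for this coupling, so Saturday's and Tuesday's runs stand in for them. Saturday's run is the flask asked about, followed as far as 90.0 min.

| setting | Saturday's | Tuesday's | flask |
|---|---|---|---|
| starting material | 0.40 M | 0.40 M | 0.40 M |
| second substrate | 2 equiv | 2 equiv | 2.00 equiv |
| coupling partner | 0.95 equiv | 0.95 equiv | 0.950 equiv |
| free catalyst | 0.2 mol% | 0.2 mol% | 0.2 mol% |
| temperature | 60 °C | 45 °C | 60 °C |
| remark | the very flask that is asked about, followed so far | run made earlier |  |
| time |  |  | 2.5 h |

| run | time / min | target / % | starting material / % |
|---|---|---|---|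
| Saturday's | 15.0 | 5.8 | 93.5 |
| Saturday's | 30.0 | 8.5 | 90.3 |
| Saturday's | 50.0 | 12.6 | 87.7 |
| Saturday's | 60.0 | 12.1 | 88.0 |
| Saturday's | 80.0 | 12.5 | 86.5 |
| Saturday's | 90.0 | 13.3 | 87.5 |
| Tuesday's | 30.0 | 9.3 | 90.0 |
| Tuesday's | 60.0 | 15.4 | 84.0 |
| Tuesday's | 120 | 23.5 | 76.0 |
| Tuesday's | 180 | 26.9 | 73.7 |

(each reading ± 0.5 percentage points)

- dawn: at 2.5 h take out 90% of the target then present, then wait 50 min
- dusk: at 2.5 h add coupling partner, 100% of the amount charged, then wait 50 min
- noon: at 2.5 h raise the temperature by 25 K, then wait 50 min
- midnight: change nothing and wait 50 min more
- summer: at 2.5 h add free catalyst, 50.0% of the amount charged, then wait 50 min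

- target that was removed still counts
- additions bring no volume worth counting

1. target, in percent of the starting material first charged, at 2.5 h
2. which option adds most target ("none" when 2 percentage points or less is all one gets) (dawn / dusk / noon / midnight / summer / none)
3. target present, with what was taken out counted in, in percent of the starting material first charged, after midnight
4. target present, with what was taken out counted in, in percent of the starting material first charged, after summer

In the first instants, target rises in both runs. At 30.0 min, Saturday's flask at 60 °C holds 8.5%, against 9.3% in Tuesday's flask at 45 °C at the same time, so the hotter flask is not ahead. In the middle of Saturday's run, target reads 12.6% at 50.0 min and 13.3% at 90.0 min, a rise of 0.7 percentage points against a scatter of 0.5 points, while starting material still reads 87.5%. Saturday's plateau, the mean of its readings from 50.0 min on, reads 12.6%, and Tuesday's flask reads 26.9% at 180 min, about twice that plateau.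

With starting material still standing, this reckoning turns to the coupling partner, which is not read. This reckoning supposes that a rival consumer shares it, taking more when hot, and that the plateau marks its last portion:

plateau, mean of Saturday's readings from 50.0 min on = 12.6%

φ = plateau / coupling partner charged = 0.133

gain from dusk = φ × coupling partner added = 13 points

This partner yield, target made per equivalent of coupling partner charged, gives the plateau as the reckoned target at 2.5 h. Dusk is the option that brings coupling partner, and its reckoned gain is more than the margin of 2 points, so this reckoning chooses dusk and expects midnight and summer to stay at the plateau.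

The forecast gives 13.1% (12.5% to 13.8%), 13.2% after midnight and 18.2% after summer, and it chooses summer, on the ground that “the catalyst is essentially dead”. It parts from the reckoning above on the option.

The flask gives 13.0%, then 13.0% after midnight and 13.0% after summer. Dusk adds 18 points, so the best option is dusk.

    starting material + free catalyst ⇌ catalyst intermediate A (K = 1.60 L mol⁻¹, k = 54.8 L mol⁻¹ min⁻¹, Ea = 52.0 kJ mol⁻¹, ΔH = −52.0 kJ mol⁻¹)
    coupling partner + catalyst intermediate A → free catalyst + target (k = 21.2 L mol⁻¹ min⁻¹, Ea = 38.0 kJ mol⁻¹)
    second substrate + free catalyst ⇌ catalyst intermediate B (K = 15.0 L mol⁻¹, k = 24.2 L mol⁻¹ min⁻¹, Ea = 65.0 kJ mol⁻¹, ΔH = −37.0 kJ mol⁻¹)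
    coupling partner + catalyst intermediate B → free catalyst + second product (k = 210 L mol⁻¹ min⁻¹, Ea = 54.0 kJ mol⁻¹)
    2 second substrate → homo dimer (k = 0.00699 L mol⁻¹ min⁻¹, Ea = 74.0 kJ mol⁻¹)
    (constants at 60 °C)

In the flask at 150 min, the coupling partner, the limiting reagent, stands at 0% of its charge. Its use in making second product runs at 5.06 times its use in making target at 15.0 min, and at 23.0 times at 75.0 min, a ratio that is larger later. The reckoned 13 points for dusk falls below the 18 points obtained.

For a neighbour charged with 3.80 equiv of coupling partner, φ gives 50.5% of target. The computed neighbour holds 85.5% of target at 150 min, more than that, with second substrate at 5.33% and coupling partner at 41.0%, each of its own charge.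

(The numbers in the tables stem from a simulated flask for substances that don't exist; scatter was added.)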